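**Plan**

Atom numbers are those of the target: ring C1–C10, lactone carbons C11–C13 on C7/C8, C14 on C10, C15 on C4.
Retrosynthesis cuts the C6–O acyl bond, the oxirane C–O bonds, C11=C13 and the lactone O8–C12 bond, which leads back to the (4E)-cyclodec-4-en-9-one 18; then C6–C7 is cut while C4–C9 is rejoined.
This is possible because O9 and the C4=C5 alkene (masked as the oxirane) sit 1,6 in the ten-membered ring: with C4–C9 joined, ring C9–C10–C1–C2–C3–C4 is a cyclohexanol carrying a but-1-enyl group (C8=C7) on C9 and an alkoxyvinyl group (C5=C6) on quaternary C4.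
Forward, the cyclohexane comes from cis-2,6-dimethylcyclohexanone, the ten-membered ring arises by [3,3] ring expansion (step 12), then follow the γ-lactone (O8–C12), the exocyclic methylene, the oxirane and the ester.
Stereochemistry: C10 from enantioselective deprotonation, C4 from ligand-controlled allylation, C9 of the precursor from axial epoxidation anti to the C4 methyl; C6/C7 by chirality transfer through the chair; C8 by outer-face enolate hydroxylation, C9 by chelation-controlled reduction, C4/C5 by matched titanium–tartrate epoxidation.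

Key step: step 12

Assumption: 2,6-dimethylcyclohexanone is used as its cis (meso) isomer, the main component of the commercial mixture, freed from the trans isomer by base equilibration and distillation.

**Route**

Step 1
Reactants: 1 cis-2,6-dimethylcyclohexanone
Product: 2 (6R)-2,6-dimethyl-1-(trimethylsilyloxy)cyclohex-1-ene
Conditions: (R,R)-bis(1-phenylethyl)amine, n-BuLi, Me3SiCl (in situ), THF, −100 to −78 °C
Reagents that add atoms: chlorotrimethylsilane, C[Si](C)(C)Cl
Why: A C2-symmetric chiral lithium amide distinguishes the two enantiotopic axial α-hydrogens of the meso ketone (enantioselective deprotonation with in situ silylation), so C10 is left as one enantiomer; by analogy with 4-substituted cyclohexanones the R,R base should give the 6R enol ether, and the S,S base would be used if the sense proved opposite.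

Step 2
Reactants: 2 (6R)-2,6-dimethyl-1-(trimethylsilyloxy)cyclohex-1-ene
Product: 3 (2R,6R)-2-allyl-2,6-dimethylcyclohexanone
Conditions: Pd2(dba)3 (2.5 mol%), (R)-t-BuPHOX (6 mol%), diallyl carbonate, Bu4N[Ph3SiF2] (35 mol%), THF, 25 °C
Reagents that add atoms: diallyl carbonate, C=CCOC(=O)OCC=C
Why: Fluoride-initiated release of the tetrasubstituted enolate and its capture by a π-allylpalladium complex of the PHOX ligand (enantioselective Tsuji–Trost allylation) creates quaternary C4 under ligand control, the R ligand being chosen because the S ligand gives the 2S series with 2-methylcyclohexanone; the allyl group should thus enter cis to the C10 methyl, and the neutral medium leaves C10 intact.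

Step 3
Reactants: 3 (2R,6R)-2-allyl-2,6-dimethylcyclohexanone
Product: 4 (2R,6R)-2,6-dimethyl-2-[(E)-prop-1-enyl]cyclohexanone
Conditions: PdCl2(MeCN)2 (10 mol%), toluene, 60 °C
Reagents that add atoms: none
Why: Divalent palladium isomerises the terminal alkene to the more stable internal one by a hydride addition–elimination path without base, so the epimerisable C10 is not disturbed; the alkene geometry is immaterial because the next step cleaves it.

Step 4
Reactants: 4 (2R,6R)-2,6-dimethyl-2-[(E)-prop-1-enyl]cyclohexanone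
Product: 6 (1R,3R)-1,3-dimethyl-2-oxocyclohexane-1-carbaldehyde, via ozonide 5 (not isolated)
Conditions: O3, CH2Cl2, −78 °C; then PPh3, −78 °C to rt
Reagents that add atoms: ozone, [O-][O+]=O
Why: Ozonolysis with phosphine reduction of the ozonide cleaves the only alkene to the aldehyde on the quaternary carbon, which has no α-hydrogen and therefore cannot racemise or condense.

Step 5
Reactants: 6 (1R,3R)-1,3-dimethyl-2-oxocyclohexane-1-carbaldehyde
Product: 7 (2R,6R)-2-[(E)-2-iodoethenyl]-2,6-dimethylcyclohexanone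
Conditions: CrCl2, CHI3, THF, 0 °C to rt
Reagents that add atoms: iodoform, IC(I)I
Why: Takai olefination with the geminal dichromium species from CHI3 reacts with aldehydes but not with hindered ketones and gives E iodoalkenes, the bulky quaternary substituent reinforcing the trans preference.

Step 6
Reactants: 7 (2R,6R)-2-[(E)-2-iodoethenyl]-2,6-dimethylcyclohexanone
Product: 8 (1R,3R)-1-[(E)-2-iodoethenyl]-1,3-dimethyl-2-methylidenecyclohexane
Conditions: Cp2TiMe2, toluene, 70 °C, dark
Reagents that add atoms: dimethyltitanocene, [CH3-].[CH3-].[Ti+4].c1cc[cH-]c1.c1cc[cH-]c1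
Why: Petasis methylenation through a titanium methylidene and an oxatitanacyclobutane is non-basic, so the hindered, enolisable ketone should be converted without epimerisation at C10 and without touching the iodoalkene.

Step 7
Reactants: 8 (1R,3R)-1-[(E)-2-iodoethenyl]-1,3-dimethyl-2-methylidenecyclohexane
Product: 9 (3R,4R,8R)-4-[(E)-2-iodoethenyl]-4,8-dimethyl-1-oxaspiro[2.5]octane
Conditions: mCPBA, NaHCO3, CH2Cl2, 0 °C
Reagents that add atoms: 3-chloroperoxybenzoic acid, OOC(=O)c1cccc(Cl)c1
Why: Prilezhaev epoxidation picks the electron-richer 1,1-disubstituted alkene over the iodoalkene, and in the chair with the C10 methyl and the iodovinyl group equatorial the axial C4 methyl blocks the equatorial trajectory, so oxygen should arrive axially, cis to the iodovinyl group and the C10 methyl; oxygen delivery is used because a carbon nucleophile adding to ketone 7 would enter from that same open face and give the C9 epimer.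

Step 8
Reactants: 9 (3R,4R,8R)-4-[(E)-2-iodoethenyl]-4,8-dimethyl-1-oxaspiro[2.5]octane
Product: 10 (1R,2R,6R)-1-ethenyl-2-[(E)-2-iodoethenyl]-2,6-dimethylcyclohexan-1-ol
Conditions: Me3S+ I−, n-BuLi, THF, −10 °C to rt
Reagents that add atoms: trimethylsulfonium iodide, C[S+](C)C.[I-]
Why: Dimethylsulfonium methylide opens the oxirane at its CH2 carbon in an SN2 reaction and the β-alkoxy sulfonium ion is then deprotonated and loses dimethyl sulfide (one-carbon homologation of an epoxide to an allylic alcohol), so the C9–O bond and its configuration are untouched.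

Step 9
Reactants: 11 but-3-en-1-ol
Product: 12 tert-butyl(but-3-enyloxy)dimethylsilane
Conditions: TBSCl, imidazole, CH2Cl2, rt
Reagents that add atoms: tert-butylchlorodimethylsilane, CC(C)(C)[Si](C)(C)Cl
Why: Standard silylation of a primary alcohol with the silyl chloride and imidazole.

Step 10
Reactants: 10 (1R,2R,6R)-1-ethenyl-2-[(E)-2-iodoethenyl]-2,6-dimethylcyclohexan-1-ol; 12 tert-butyl(but-3-enyloxy)dimethylsilane
Product: 13 (1S,2R,6R)-1-[(E)-4-(tert-butyldimethylsilyloxy)but-1-enyl]-2-[(E)-2-iodoethenyl]-2,6-dimethylcyclohexan-1-ol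
Conditions: second-generation Hoveyda–Grubbs catalyst (5 mol%), 12 (4 equiv), CH2Cl2, 40 °C
Reagents that add atoms: none
Why: Olefin cross-metathesis between a hindered tertiary allylic alcohol that does not homodimerise and an unhindered terminal alkene is selective for the cross product and thermodynamically E, while the iodoalkene on the quaternary carbon is too hindered and electron-poor to enter the cycle.

Step 11
Reactants: 13 (1S,2R,6R)-1-[(E)-4-(tert-butyldimethylsilyloxy)but-1-enyl]-2-[(E)-2-iodoethenyl]-2,6-dimethylcyclohexan-1-ol; 14 4-methoxybenzyl alcohol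
Product: 15 (1S,2R,6R)-1-[(E)-4-(tert-butyldimethylsilyloxy)but-1-enyl]-2-[(E)-2-(4-methoxybenzyloxy)ethenyl]-2,6-dimethylcyclohexan-1-ol
Conditions: CuI (10 mol%), 3,4,7,8-tetramethyl-1,10-phenanthroline (20 mol%), Cs2CO3, toluene, 80 °C
Reagents that add atoms: none
Why: Copper-catalysed Ullmann-type C–O coupling of an iodoalkene with a primary alcohol proceeds with retention of geometry and so gives the E enol ether; the carbonate base does not ionise the hindered tertiary alcohol to a useful extent, and a trans iodoalkene cannot cyclise onto it.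

Step 12
Reactants: 15 (1S,2R,6R)-1-[(E)-4-(tert-butyldimethylsilyloxy)but-1-enyl]-2-[(E)-2-(4-methoxybenzyloxy)ethenyl]-2,6-dimethylcyclohexan-1-ol
Product: 18 (4E,6R,7S,10R)-6-(4-methoxybenzyloxy)-4,10-dimethyl-7-[2-(tert-butyldimethylsilyloxy)ethyl]cyclodec-4-en-9-one, via potassium alkoxide 16 (not isolated), via potassium enolate 17 (not isolated)
Conditions: KH, 18-crown-6, THF, 0 °C to rt; then aq NH4Cl, −78 °C
Reagents that add atoms: none
Why: KH with 18-crown-6 forms the dissociated alkoxide 16, whose oxyanion weakens the C4–C9 bond, and the 1,5-diene C7=C8–C9–C4–C5=C6 then undergoes a concerted [3,3]-sigmatropic shift (anionic oxy-Cope rearrangement, the closest precedent being trans-1,2-dialkenylcyclohexanols giving (E)-cyclodec-5-enones) that forms C6–C7, breaks C4–C9 and gives enolate 17, protonated at C8 on work-up. The ten-membered ring is not closed end to end: it arises by four-atom expansion of the cyclohexane through a six-membered chair transition state. Because the alkenyl groups are trans-diequatorial, the ring bonds C9–C10 and C4–C3 are equatorial on that chair, so C4=C5 and the enolate C8=C9 are both E within the new ring. C6 and C7 are created together: the E geometry of both alkenes puts OPMB and the C11 chain equatorial, which fixes their relative configuration, and the configurations of C9 and C4 in 15 fix which enantiomeric chair is used (chirality transfer), giving 6R,7S. The step needs chair over boat and a single reactive cyclohexane conformer; the trans alkenyl groups and the equatorial C10 methyl, which keeps O9 and C15 axial, secure both. C10 is a spectator and its hydrogen ends in the plane of the new carbonyl, which should protect it from epimerisation.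

Step 13
Reactants: 18 (4E,6R,7S,10R)-6-(4-methoxybenzyloxy)-4,10-dimethyl-7-[2-(tert-butyldimethylsilyloxy)ethyl]cyclodec-4-en-9-one
Product: 20 (4E,6S,7S,8S,10R)-8-hydroxy-6-(4-methoxybenzyloxy)-4,10-dimethyl-7-[2-(tert-butyldimethylsilyloxy)ethyl]cyclodec-4-en-9-one, via sodium enolate 19 (not isolated)
Conditions: NaN(SiMe3)2, THF, −78 °C; 2-(phenylsulfonyl)-3-phenyloxaziridine, −78 °C; aq NH4Cl
Reagents that add atoms: 2-(phenylsulfonyl)-3-phenyloxaziridine, O=S(=O)(N1OC1c1ccccc1)c1ccccc1
Why: Kinetic deprotonation with NaN(SiMe3)2 removes the outward C8 hydrogen that is aligned with the carbonyl π system (C10–H lies in the carbonyl plane and is tertiary) and gives the sodium enolate 19 with the trans ring geometry already met in 17, and the oxaziridine (Davis enolate hydroxylation, for which sodium enolates are the usual partners) can reach only the outer face of this ring enolate, so OH takes the place of that hydrogen and C8 becomes S, trans to the C11 chain on C7.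

Step 14
Reactants: 20 (4E,6S,7S,8S,10R)-8-hydroxy-6-(4-methoxybenzyloxy)-4,10-dimethyl-7-[2-(tert-butyldimethylsilyloxy)ethyl]cyclodec-4-en-9-one
Product: 21 (4E,6S,7S,8S,9R,10R)-6-(4-methoxybenzyloxy)-4,10-dimethyl-7-[2-(tert-butyldimethylsilyloxy)ethyl]cyclodec-4-ene-8,9-diol
Conditions: Zn(BH4)2, Et2O, −20 °C; aq NH4Cl
Reagents that add atoms: none
Why: Zinc chelates O8 and the carbonyl oxygen in a five-membered ring (chelation-controlled reduction of an α-hydroxy ketone, Cram chelate model) and hydride adds from the side of the C8 hydrogen, which is also the outer face of the ring, giving the 8,9-erythro diol with C9 R.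

Step 15
Reactants: 21 (4E,6S,7S,8S,9R,10R)-6-(4-methoxybenzyloxy)-4,10-dimethyl-7-[2-(tert-butyldimethylsilyloxy)ethyl]cyclodec-4-ene-8,9-diol
Product: 22 (4E,6S,7S,8S,9R,10R)-7-(2-hydroxyethyl)-6-(4-methoxybenzyloxy)-4,10-dimethylcyclodec-4-ene-8,9-diol
Conditions: Bu4NF, THF, 0 °C to rt
Reagents that add atoms: none
Why: Fluoride cleaves the primary silyl ether through pentacoordinate silicon; the secondary alcohols and the PMB ether are inert.

Step 16
Reactants: 22 (4E,6S,7S,8S,9R,10R)-7-(2-hydroxyethyl)-6-(4-methoxybenzyloxy)-4,10-dimethylcyclodec-4-ene-8,9-diol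
Product: 24 (4E,6S,7R,8S,9R,10R)-9-hydroxy-6-(4-methoxybenzyloxy)-13-norgermacr-4-en-12,8-olide, via lactol 23 (not isolated)
Conditions: TEMPO (20 mol%), PhI(OAc)2 (2.5 equiv), CH2Cl2, rt
Reagents that add atoms: none
Why: The oxoammonium salt from TEMPO oxidises only the primary alcohol, the aldehyde closes to the five-membered lactol with the C8 hydroxyl in preference to a bridged six-membered lactol through O9, and a second oxidation gives the trans-fused γ-lactone (oxidative lactonisation of a 1,4-diol).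

Step 17
Reactants: 24 (4E,6S,7R,8S,9R,10R)-9-hydroxy-6-(4-methoxybenzyloxy)-13-norgermacr-4-en-12,8-olide
Product: 25 (4E,6S,7R,8S,9R,10R)-6-(4-methoxybenzyloxy)-9-(triethylsilyloxy)-13-norgermacr-4-en-12,8-olide
Conditions: Et3SiOTf, 2,6-lutidine, CH2Cl2, −78 °C
Reagents that add atoms: triethylsilyl trifluoromethanesulfonate, CC[Si](CC)(CC)OS(=O)(=O)C(F)(F)F
Why: Silylation of the remaining secondary alcohol with the silyl triflate and a hindered base masks O9 for the enolate chemistry and for the later acylation of O6.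

Step 18
Reactants: 25 (4E,6S,7R,8S,9R,10R)-6-(4-methoxybenzyloxy)-9-(triethylsilyloxy)-13-norgermacr-4-en-12,8-olide
Product: 29 (4E,6S,7R,8S,9R,10R)-6-(4-methoxybenzyloxy)-9-(triethylsilyloxy)germacra-4,11(13)-dien-12,8-olide, via lithium enolate 26 (not isolated), via Mannich base 27 (not isolated), via ammonium iodide 28 (not isolated)
Conditions: LiN(iPr)2, THF, −78 °C; CH2=NMe2+ I−, −78 °C to rt; MeI, MeOH, rt; aq NaHCO3, CH2Cl2
Reagents that add atoms: N,N-dimethylmethyleneiminium iodide (Eschenmoser's salt), C=[N+](C)C.[I-]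
Why: The lithium enolate of the γ-lactone adds to the iminium salt (Mannich reaction), and quaternisation followed by base-induced E1cB elimination of trimethylamine installs the exocyclic C11=C13 alkene; the configuration at C11 of 27 is of no consequence.

Step 19
Reactants: 29 (4E,6S,7R,8S,9R,10R)-6-(4-methoxybenzyloxy)-9-(triethylsilyloxy)germacra-4,11(13)-dien-12,8-olide
Product: 30 (4E,6S,7R,8S,9R,10R)-6-hydroxy-9-(triethylsilyloxy)germacra-4,11(13)-dien-12,8-olide
Conditions: DDQ, CH2Cl2/pH 7 buffer, 0 °C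
Reagents that add atoms: none
Why: DDQ oxidises the electron-rich benzyl ether by hydride abstraction and the oxocarbenium ion is hydrolysed, freeing the allylic C6 hydroxyl while the silyl ether, the lactone and both alkenes remain.

Step 20
Reactants: 30 (4E,6S,7R,8S,9R,10R)-6-hydroxy-9-(triethylsilyloxy)germacra-4,11(13)-dien-12,8-olide
Product: 31 (4R,5R,6R,7R,8S,9R,10R)-4,5-epoxy-6-hydroxy-9-(triethylsilyloxy)germacr-11(13)-en-12,8-olide
Conditions: Ti(OiPr)4, D-(−)-diisopropyl tartrate, t-BuOOH, 4 Å MS, CH2Cl2, −20 °C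
Reagents that add atoms: tert-butyl hydroperoxide, CC(C)(C)OO
Why: Titanium–tartrate (Sharpless–Katsuki) epoxidation of a secondary allylic alcohol delivers oxygen to the alkene face opposite the carbon substituent of the carbinol centre (here C7) when the substrate enantiomer is matched to the tartrate, which for the C6 configuration of 30 should be the D-(−) ester, giving the erythro 4R,5R epoxy alcohol; reagent control is chosen because A(1,3) strain with the cis C4 methyl makes peracid and vanadium epoxidations favour the threo isomer.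

Step 21
Reactants: 31 (4R,5R,6R,7R,8S,9R,10R)-4,5-epoxy-6-hydroxy-9-(triethylsilyloxy)germacr-11(13)-en-12,8-olide; 32 angelic acid
Product: 33 (4R,5R,6R,7R,8S,9R,10R)-6-angeloyloxy-4,5-epoxy-9-(triethylsilyloxy)germacr-11(13)-en-12,8-olide
Conditions: 32, 2,4,6-Cl3C6H2COCl, Et3N, toluene, rt; then 31, 80 °C
Reagents that add atoms: none
Why: Esterification through the mixed anhydride with 2,4,6-trichlorobenzoic acid (Yamaguchi-type acylation) without a nucleophilic pyridine catalyst acylates the hindered alcohol while avoiding the addition–elimination path that isomerises angelates to tiglates.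

Step 22
Reactants: 33 (4R,5R,6R,7R,8S,9R,10R)-6-angeloyloxy-4,5-epoxy-9-(triethylsilyloxy)germacr-11(13)-en-12,8-olide
Product: 34 (4R,5R,6R,7S,8S,9R,10R)-6-angeloyloxy-4,5-epoxy-9-hydroxygermacr-11(13)-en-12,8-olide
Conditions: HF·pyridine, pyridine, THF, 0 °C
Reagents that add atoms: none
Why: Buffered HF·pyridine cleaves the secondary triethylsilyl ether under conditions in which the oxirane (no transannular alkene to open it), the angelate and the methylene lactone should survive.

**Compound list**

1 | cis-2,6-dimethylcyclohexanone (meso, 2R,6S) | C[C@H]1CCC[C@@H](C)C1=O | starting material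
2 | (6R)-2,6-dimethyl-1-(trimethylsilyloxy)cyclohex-1-ene | C[Si](C)(C)OC1=C(C)CCC[C@H]1C | intermediate
3 | (2R,6R)-2-allyl-2,6-dimethylcyclohexanone | O=C1[C@H](C)CCC[C@]1(C)CC=C | intermediate
4 | (2R,6R)-2,6-dimethyl-2-[(E)-prop-1-enyl]cyclohexanone | O=C1[C@H](C)CCC[C@]1(C)/C=C/C | intermediate
5 | (2R,6R)-2,6-dimethyl-2-(5-methyl-1,2,4-trioxolan-3-yl)cyclohexanone (ozonide, epimers at the trioxolane carbons) | O=C1[C@H](C)CCC[C@]1(C)C1OOC(C)O1 | intermediate
6 | (1R,3R)-1,3-dimethyl-2-oxocyclohexane-1-carbaldehyde | O=C1[C@H](C)CCC[C@]1(C)C=O | intermediate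
7 | (2R,6R)-2-[(E)-2-iodoethenyl]-2,6-dimethylcyclohexanone | O=C1[C@H](C)CCC[C@]1(C)/C=C/I | intermediate
8 | (1R,3R)-1-[(E)-2-iodoethenyl]-1,3-dimethyl-2-methylidenecyclohexane | C=C1[C@H](C)CCC[C@]1(C)/C=C/I | intermediate
9 | (3R,4R,8R)-4-[(E)-2-iodoethenyl]-4,8-dimethyl-1-oxaspiro[2.5]octane | C1O[C@@]12[C@H](C)CCC[C@]2(C)/C=C/I | intermediate
10 | (1R,2R,6R)-1-ethenyl-2-[(E)-2-iodoethenyl]-2,6-dimethylcyclohexan-1-ol | O[C@]1(C=C)[C@H](C)CCC[C@]1(C)/C=C/I | intermediate
11 | but-3-en-1-ol | C=CCCO | starting material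
12 | tert-butyl(but-3-enyloxy)dimethylsilane | C=CCCO[Si](C)(C)C(C)(C)C | intermediate
13 | (1S,2R,6R)-1-[(E)-4-(tert-butyldimethylsilyloxy)but-1-enyl]-2-[(E)-2-iodoethenyl]-2,6-dimethylcyclohexan-1-ol | O[C@]1(/C=C/CCO[Si](C)(C)C(C)(C)C)[C@H](C)CCC[C@]1(C)/C=C/I | intermediate
14 | 4-methoxybenzyl alcohol | COc1ccc(CO)cc1 | starting material
15 | (1S,2R,6R)-1-[(E)-4-(tert-butyldimethylsilyloxy)but-1-enyl]-2-[(E)-2-(4-methoxybenzyloxy)ethenyl]-2,6-dimethylcyclohexan-1-ol | O[C@]1(/C=C/CCO[Si](C)(C)C(C)(C)C)[C@H](C)CCC[C@]1(C)/C=C/OCc2ccc(OC)cc2 | intermediate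
16 | potassium alkoxide of 15 | [K+].[O-][C@]1(/C=C/CCO[Si](C)(C)C(C)(C)C)[C@H](C)CCC[C@]1(C)/C=C/OCc2ccc(OC)cc2 | intermediate
17 | potassium (4E,6R,7S,8Z,10R)-6-(4-methoxybenzyloxy)-4,10-dimethyl-7-[2-(tert-butyldimethylsilyloxy)ethyl]cyclodeca-4,8-dien-9-olate (ring carbons C7 and C10 trans on C8=C9) | [K+].[O-]/C1=C\[C@H](CCO[Si](C)(C)C(C)(C)C)[C@@H](OCc2ccc(OC)cc2)/C=C(C)/CCC[C@H]1C | intermediate
18 | (4E,6R,7S,10R)-6-(4-methoxybenzyloxy)-4,10-dimethyl-7-[2-(tert-butyldimethylsilyloxy)ethyl]cyclodec-4-en-9-one | C1C(=O)[C@H](C)CCC/C(C)=C/[C@H](OCc2ccc(OC)cc2)[C@H]1CCO[Si](C)(C)C(C)(C)C | intermediate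
19 | sodium (4E,6R,7S,8Z,10R)-6-(4-methoxybenzyloxy)-4,10-dimethyl-7-[2-(tert-butyldimethylsilyloxy)ethyl]cyclodeca-4,8-dien-9-olate (ring carbons C7 and C10 trans on C8=C9) | [Na+].[O-]/C1=C\[C@H](CCO[Si](C)(C)C(C)(C)C)[C@@H](OCc2ccc(OC)cc2)/C=C(C)/CCC[C@H]1C | intermediate
20 | (4E,6S,7S,8S,10R)-8-hydroxy-6-(4-methoxybenzyloxy)-4,10-dimethyl-7-[2-(tert-butyldimethylsilyloxy)ethyl]cyclodec-4-en-9-one | O=C1[C@@H](O)[C@H](CCO[Si](C)(C)C(C)(C)C)[C@@H](OCc2ccc(OC)cc2)/C=C(C)/CCC[C@H]1C | intermediate
21 | (4E,6S,7S,8S,9R,10R)-6-(4-methoxybenzyloxy)-4,10-dimethyl-7-[2-(tert-butyldimethylsilyloxy)ethyl]cyclodec-4-ene-8,9-diol | O[C@H]1[C@@H](O)[C@H](CCO[Si](C)(C)C(C)(C)C)[C@@H](OCc2ccc(OC)cc2)/C=C(C)/CCC[C@H]1C | intermediate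
22 | (4E,6S,7S,8S,9R,10R)-7-(2-hydroxyethyl)-6-(4-methoxybenzyloxy)-4,10-dimethylcyclodec-4-ene-8,9-diol | O[C@H]1[C@@H](O)[C@H](CCO)[C@@H](OCc2ccc(OC)cc2)/C=C(C)/CCC[C@H]1C | intermediate
23 | (4E,6S,7R,8S,9R,10R)-8,12-epoxy-6-(4-methoxybenzyloxy)-13-norgermacr-4-ene-9,12-diol (lactol, both C12 epimers, in equilibrium with the open hydroxy aldehyde) | O[C@H]1[C@H]2OC(O)C[C@@H]2[C@@H](OCc3ccc(OC)cc3)/C=C(C)/CCC[C@H]1C | intermediate
24 | (4E,6S,7R,8S,9R,10R)-9-hydroxy-6-(4-methoxybenzyloxy)-13-norgermacr-4-en-12,8-olide (trans-fused γ-lactone) | O[C@H]1[C@H]2OC(=O)C[C@@H]2[C@@H](OCc3ccc(OC)cc3)/C=C(C)/CCC[C@H]1C | intermediate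
25 | (4E,6S,7R,8S,9R,10R)-6-(4-methoxybenzyloxy)-9-(triethylsilyloxy)-13-norgermacr-4-en-12,8-olide | CC[Si](CC)(CC)O[C@H]1[C@H]2OC(=O)C[C@@H]2[C@@H](OCc3ccc(OC)cc3)/C=C(C)/CCC[C@H]1C | intermediate
26 | lithium enolate of lactone 25 (C11=C12 enolate) | [Li+].CC[Si](CC)(CC)O[C@H]1[C@H]2OC([O-])=C[C@@H]2[C@@H](OCc3ccc(OC)cc3)/C=C(C)/CCC[C@H]1C | intermediate
27 | (4E,6S,7R,8S,9R,10R)-13-(dimethylamino)-6-(4-methoxybenzyloxy)-9-(triethylsilyloxy)germacr-4-en-12,8-olide (both C11 epimers) | CC[Si](CC)(CC)O[C@H]1[C@H]2OC(=O)C(CN(C)C)[C@@H]2[C@@H](OCc3ccc(OC)cc3)/C=C(C)/CCC[C@H]1C | intermediate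
28 | trimethylammonium iodide of 27 (both C11 epimers) | [I-].CC[Si](CC)(CC)O[C@H]1[C@H]2OC(=O)C(C[N+](C)(C)C)[C@@H]2[C@@H](OCc3ccc(OC)cc3)/C=C(C)/CCC[C@H]1C | intermediate
29 | (4E,6S,7R,8S,9R,10R)-6-(4-methoxybenzyloxy)-9-(triethylsilyloxy)germacra-4,11(13)-dien-12,8-olide | CC[Si](CC)(CC)O[C@H]1[C@H]2OC(=O)C(=C)[C@@H]2[C@@H](OCc3ccc(OC)cc3)/C=C(C)/CCC[C@H]1C | intermediate
30 | (4E,6S,7R,8S,9R,10R)-6-hydroxy-9-(triethylsilyloxy)germacra-4,11(13)-dien-12,8-olide | CC[Si](CC)(CC)O[C@H]1[C@H]2OC(=O)C(=C)[C@@H]2[C@@H](O)/C=C(C)/CCC[C@H]1C | intermediate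
31 | (4R,5R,6R,7R,8S,9R,10R)-4,5-epoxy-6-hydroxy-9-(triethylsilyloxy)germacr-11(13)-en-12,8-olide | CC[Si](CC)(CC)O[C@H]1[C@H]2OC(=O)C(=C)[C@@H]2[C@@H](O)[C@H]3O[C@]3(C)CCC[C@H]1C | intermediate
32 | angelic acid, (Z)-2-methylbut-2-enoic acid | C/C=C(/C)C(=O)O | starting material
33 | (4R,5R,6R,7R,8S,9R,10R)-6-angeloyloxy-4,5-epoxy-9-(triethylsilyloxy)germacr-11(13)-en-12,8-olide | CC[Si](CC)(CC)O[C@H]1[C@H]2OC(=O)C(=C)[C@@H]2[C@@H](OC(=O)/C(C)=C\C)[C@H]3O[C@]3(C)CCC[C@H]1C | intermediate
34 | (4R,5R,6R,7S,8S,9R,10R)-6-angeloyloxy-4,5-epoxy-9-hydroxygermacr-11(13)-en-12,8-olide | C=C1C(=O)O[C@@H]2[C@H](O)[C@H](C)CCC[C@@]3(C)O[C@@H]3[C@H](OC(=O)/C(C)=C\C)[C@@H]12 | target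

**Step count and risks**

Total: 22 steps (21 on the main line plus the silylation of 11). Longest linear sequence: 21 steps, from 1 to 34 (steps 1–8 and 10–22).

Steps most likely to fail:

1. Step 20. The matched titanium–tartrate transition state needs the C6–O bond close to the alkene plane beside the cis C4 methyl and the ring folded to the opposite side; A(1,3) strain and the ring conformation may make the reaction slow or let the substrate-preferred threo epoxidation compete, giving poor facial selectivity. The fallback uses the substrate preference instead of fighting it. It sets out from 30: Mitsunobu inversion with formic acid (PPh3, diisopropyl azodicarboxylate) gives the 6-epi formate F1, mild methanolysis (KHCO3, MeOH, 0 °C) gives the 6-epi allylic alcohol F2, and hydroxyl-directed epoxidation with VO(acac)2 and t-BuOOH, now in the threo sense favoured by A(1,3) strain, should give the 4R,5R epoxide of the 6-epi alcohol F3. A second Mitsunobu reaction, this time with angelic acid, inverts C6 and installs the ester in one operation, so the fallback returns to the route at 33.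

2. Step 8. The SN2 opening takes place at a neopentyl-type CH2 next to a carbon flanked by a quaternary and a tertiary centre; it may be so slow that the ylide decomposes or attacks the iodoalkene. The fallback replaces the epoxide by a diol and sets out from 8: dihydroxylation with catalytic OsO4 and N-methylmorpholine N-oxide, expected from the same face anti to the axial C4 methyl, gives the diol F4; oxidation of its primary alcohol (SO3·pyridine, DMSO, iPr2NEt) gives the α-hydroxy aldehyde F5; Wittig methylenation (Ph3P=CH2, THF) then returns to the route at 10.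

3. Step 13. Re-enolisation of 18 may not reproduce the trans ring enolate of the rearrangement, or may occur partly toward C10, so that the oxidation loses facial or positional selectivity. The fallback fixes the enolate geometry at the moment it is formed and sets out from 15: the rearrangement is run as in step 12 but enolate 17 is quenched at −78 °C with Me3SiCl and Et3N to give the trimethylsilyl enol ether F6. Rubottom oxidation with dimethyldioxirane at −78 °C, where the enol ether reacts far faster than the trisubstituted alkene and only its outer face is open, gives the silyloxy oxirane F7, and dilute citric acid in methanol opens it to the hydroxy ketone, returning to the route at 20.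

**Further compounds**

F1 | step 20 | (4E,6R,7R,8S,9R,10R)-6-formyloxy-9-(triethylsilyloxy)germacra-4,11(13)-dien-12,8-olide (6-epi formate) | CC[Si](CC)(CC)O[C@H]1[C@H]2OC(=O)C(=C)[C@@H]2[C@H](OC=O)/C=C(C)/CCC[C@H]1C
F2 | step 20 | (4E,6R,7R,8S,9R,10R)-6-hydroxy-9-(triethylsilyloxy)germacra-4,11(13)-dien-12,8-olide (6-epi allylic alcohol) | CC[Si](CC)(CC)O[C@H]1[C@H]2OC(=O)C(=C)[C@@H]2[C@H](O)/C=C(C)/CCC[C@H]1C
F3 | step 20 | (4R,5R,6S,7R,8S,9R,10R)-4,5-epoxy-6-hydroxy-9-(triethylsilyloxy)germacr-11(13)-en-12,8-olide (4R,5R epoxide of the 6-epi alcohol) | CC[Si](CC)(CC)O[C@H]1[C@H]2OC(=O)C(=C)[C@@H]2[C@H](O)[C@H]3O[C@]3(C)CCC[C@H]1C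
F4 | step 8 | (1R,2R,6R)-1-(hydroxymethyl)-2-[(E)-2-iodoethenyl]-2,6-dimethylcyclohexan-1-ol | O[C@]1(CO)[C@H](C)CCC[C@]1(C)/C=C/I
F5 | step 8 | (1R,2R,6R)-1-hydroxy-2-[(E)-2-iodoethenyl]-2,6-dimethylcyclohexane-1-carbaldehyde | O[C@]1(C=O)[C@H](C)CCC[C@]1(C)/C=C/I
F6 | step 13 | (4E,6R,7S,8Z,10R)-6-(4-methoxybenzyloxy)-4,10-dimethyl-7-[2-(tert-butyldimethylsilyloxy)ethyl]-9-(trimethylsilyloxy)cyclodeca-4,8-diene | C[Si](C)(C)O/C1=C\[C@H](CCO[Si](C)(C)C(C)(C)C)[C@@H](OCc2ccc(OC)cc2)/C=C(C)/CCC[C@H]1C
F7 | step 13 | (4E,6S,7R,8S,9R,10R)-8,9-epoxy-6-(4-methoxybenzyloxy)-4,10-dimethyl-7-[2-(tert-butyldimethylsilyloxy)ethyl]-9-(trimethylsilyloxy)cyclodec-4-ene | C[Si](C)(C)O[C@@]12O[C@H]1[C@H](CCO[Si](C)(C)C(C)(C)C)[C@@H](OCc3ccc(OC)cc3)/C=C(C)/CCC[C@H]2C
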